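**Retrosynthetic overview**
1. Sodwanone B ⇐ selective C=C hydrogenation of ring‑A enone **16** ⇐ catalytic asymmetric dearomative 6‑endo‑dig C‑alkylation of the fully substituted catechol–ynone **15** (forms ring A last and sets the angular quaternary carbon).
2. **15** ⇐ IBX ortho‑oxygenation and acetylide opening of aryl lactone **13**.
3. Right half of **13** ⇐ one epoxide‑opening cascade of diepoxy‑alkene **11** (oxepane, then cyclohexane), followed by face‑selective hydrogenation.
4. **11** ⇐ B‑alkyl Suzuki coupling of aryl triflate **5** with diepoxy‑diene **10** (farnesyl acetate, Shi diepoxidation).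
5. **5** ⇐ 2,6‑xylenol by oxidation to the quinone and ketene‑acetal annulation (installs the hindered aryl–CMe2–C(=O) unit).

Assumptions: the L‑fructose‑derived (ent‑)Shi ketone and both pseudo‑enantiomeric cinchona catalysts are bought as reagents. **14** is drawn as the open hydroxy‑ynone although it equilibrates with its cyclic hemiketal. **12** is carried as a mixture of alkene regioisomers.

---

**Step 1**
Reactants: **1** 2,6‑dimethylphenol
Product: **2** 2,6‑dimethyl‑1,4‑benzoquinone
Conditions: O2 (1 atm), Co(salen) 5 mol%, DMF, rt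
Reagents that add atoms: dioxygen, O=O
Why: Cobalt‑salen catalysed para‑oxygenation of a 2,6‑dialkylphenol (oxidative dearomatisation) gives the p‑quinone cleanly.

**Step 2**
Reactants: **2**; **3** 1‑methoxy‑2‑methyl‑1‑(trimethylsilyloxy)prop‑1‑ene
Product: **4** 5‑hydroxy‑3,3,4,6‑tetramethyl‑1‑benzofuran‑2(3H)‑one
Conditions: TiCl4, CH2Cl2, −78 °C; then TsOH·H2O, toluene, 80 °C
Reagents that add atoms: none beyond the two reactants
Why: Mukaiyama–Michael addition of the tetrasubstituted ketene acetal to the only unsubstituted quinone carbon, then re‑aromatisation and lactonisation onto the adjacent phenol, builds the congested aryl–CMe2–C(=O) bond (the two free positions are equivalent, so there is no regiochemical issue).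

**Step 3**
Reactants: **4**
Product: **5** 3,3,4,6‑tetramethyl‑2‑oxo‑2,3‑dihydro‑1‑benzofuran‑5‑yl triflate
Conditions: Tf2O, pyridine, CH2Cl2, 0 °C
Reagents that add atoms: triflic anhydride, O=S(=O)(C(F)(F)F)OS(=O)(=O)C(F)(F)F
Why: Standard O‑sulfonylation of the remaining (di‑ortho‑methyl) phenol; the lactone is inert.

**Step 4**
Reactants: **6** (2E,6E)‑farnesyl acetate
Product: **7** (2E,6S,7S,10S)‑6,7:10,11‑diepoxy‑3,7,11‑trimethyldodec‑2‑en‑1‑yl acetate
Conditions: ent‑Shi ketone (L‑fructose‑derived, 0.6 equiv), Oxone, K2CO3, Bu4NHSO4, MeCN/DMM/aq. borate buffer, 0 °C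
Reagents that add atoms: Oxone (KHSO5), [K+].OOS(=O)(=O)[O-]
Why: Shi asymmetric epoxidation; the chiral dioxirane sets the (6S,7S) and (10S) epoxides by reagent control, and the allylic acetate deactivates the 2,3‑alkene so it survives.

**Step 5**
Reactants: **7**
Product: **8** (2E,6S,7S,10S)‑6,7:10,11‑diepoxy‑3,7,11‑trimethyldodec‑2‑en‑1‑ol
Conditions: K2CO3, MeOH, 0 °C → rt
Reagents that add atoms: none
Why: Mild transesterification; trisubstituted epoxides are stable to methoxide.

**Step 6**
Reactants: **8**
Product: **9** (2E,6S,7S,10S)‑6,7:10,11‑diepoxy‑3,7,11‑trimethyldodec‑2‑enal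
Conditions: MnO2, CH2Cl2, rt
Reagents that add atoms: none
Why: Chemoselective allylic alcohol oxidation under neutral conditions preserves the epoxides and the E‑alkene.

**Step 7**
Reactants: **9**
Product: **10** (3E,7S,8S,11S)‑7,8:11,12‑diepoxy‑4,8,12‑trimethyltrideca‑1,3‑diene
Conditions: Ph3PCH3Br, KHMDS, THF, −78 → 0 °C
Reagents that add atoms: methyltriphenylphosphonium bromide, C[P+](c1ccccc1)(c1ccccc1)c1ccccc1.[Br-]
Why: Wittig methylenation of the enal gives the terminal 1,3‑diene without touching the trisubstituted alkene geometry or the epoxides.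

**Step 8**
Reactants: **10**; **5**
Product: **11** 5‑[(3E,7S,8S,11S)‑7,8:11,12‑diepoxy‑4,8,12‑trimethyltridec‑3‑en‑1‑yl]‑3,3,4,6‑tetramethyl‑1‑benzofuran‑2(3H)‑one
Conditions: 9‑BBN, THF, 0 °C → rt; then **5**, Pd(OAc)2/SPhos, K3PO4·H2O, THF, 40 °C
Reagents that add atoms: none (9‑BBN contributes only H)
Why: 9‑BBN hydroborates the terminal CH2 of the 4,4‑disubstituted diene (as in homoprenyl‑9‑BBN formation), and B‑alkyl Suzuki–Miyaura coupling with the hindered aryl triflate forms the ArCH2CH2–CH=C(Me) link.

**Step 9**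
Reactants: **11**
Product: **12** 5‑{2‑[(3S,5aS,6R,9aS)‑3‑hydroxy‑2,2,5a‑trimethyl‑7‑methylidenedecahydro‑1‑benzoxepin‑6‑yl]ethyl}‑3,3,4,6‑tetramethyl‑1‑benzofuran‑2(3H)‑one, with its endocyclic alkene regioisomers
Conditions: TMSOTf (1.5 equiv), 2,6‑di‑tert‑butyl‑4‑methylpyridine, CH2Cl2, −78 °C; then 1 M HCl, THF
Reagents that add atoms: none
Why: In this tandem oxa/carbacyclisation the activated terminal epoxide is opened at its tertiary carbon by the internal epoxide oxygen; the resulting epoxonium is opened at its tertiary carbon by the E‑alkene through a chair transition state. This gives the trans‑fused oxepane–cyclohexane (C9a–O retained, C5a inverted, side chain equatorial and cis to the angular methyl), and the cation is quenched by proton loss. Arene trapping is blocked because both ortho positions carry methyl groups.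

**Step 10**
Reactants: **12** (isomer mixture)
Product: **13** 5‑{2‑[(3S,5aS,6R,7R,9aS)‑3‑hydroxy‑2,2,5a,7‑tetramethyldecahydro‑1‑benzoxepin‑6‑yl]ethyl}‑3,3,4,6‑tetramethyl‑1‑benzofuran‑2(3H)‑one
Conditions: H2 (3 atm), PtO2, EtOAc, rt
Reagents that add atoms: none
Why: Heterogeneous hydrogenation delivers H2 to the face opposite the axial angular methyl, as with labdane 8(17)‑enes, so every alkene isomer converges on the axial secondary methyl (7R); any minor epimer is removed by chromatography.

**Step 11**
Reactants: **13**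
Product: **14** 4‑(2‑hydroxy‑4,6‑dimethyl‑5‑{2‑[(3S,5aS,6R,7R,9aS)‑3‑hydroxy‑2,2,5a,7‑tetramethyldecahydro‑1‑benzoxepin‑6‑yl]ethyl}phenyl)‑4‑methylpent‑1‑yn‑3‑one
Conditions: HC≡CLi (acetylene, n‑BuLi; 3.5 equiv), BF3·OEt2, THF, −78 °C; NH4Cl
Reagents that add atoms: lithium acetylide, [Li]C#C
Why: BF3‑mediated alkynylation of the aryl lactone stops at the tetrahedral adduct, so work‑up gives the mono‑addition hydroxy‑ynone and frees the phenol; the secondary alcohol only consumes one equivalent of acetylide.

**Step 12**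
Reactants: **14**
Product: **15** (5aS,6R,7R,9aS)‑6‑{2‑[3,4‑dihydroxy‑2,6‑dimethyl‑5‑(2‑methyl‑3‑oxopent‑4‑yn‑2‑yl)phenyl]ethyl}‑2,2,5a,7‑tetramethyloctahydro‑1‑benzoxepin‑3(2H)‑one
Conditions: IBX (3.5 equiv), DMSO, rt; then aq. Na2S2O4; handle under Ar
Reagents that add atoms: IBX, O=C1OI(=O)(O)c2ccccc12
Why: IBX oxidises the secondary alcohol to the oxepanone and oxygenates the phenol at its only free ortho position to the o‑quinone; dithionite then reduces the quinone to the catechol.

**Step 13 (key step)**
Reactants: **15**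
Product: **16** (8aR)‑4‑hydroxy‑2,5,5,8a‑tetramethyl‑1‑{2‑[(5aS,6R,7R,9aS)‑2,2,5a,7‑tetramethyl‑3‑oxodecahydro‑1‑benzoxepin‑6‑yl]ethyl}naphthalene‑3,6(5H,8aH)‑dione
Conditions: (DHQ)2PHAL or (DHQD)2PHAL 10 mol% (whichever gives 8aR), toluene, −20 °C → rt, degassed
Reagents that add atoms: none
Why: Proposed new method: the cinchona base forms a chiral, H‑bonded ion pair with the catechol mono‑anion, and the ring carbon para to the phenoxide oxygen (the methyl‑bearing carbon next to the tether) adds 6‑endo‑dig to the ynone β‑carbon; because that carbon carries a methyl group the adduct cannot re‑aromatise and collapses to the 2‑hydroxy cross‑conjugated dienone, so ring A and the (R) angular quaternary centre form in one step under catalyst control (the right‑half stereocentres are too remote to matter). The alkyne acceptor makes the C‑alkylation irreversible, and the neighbouring OH stays protonated and H‑bonded, which disfavours 7‑endo O‑attack. Closest known reaction types: Ar2‑6 phenolate para‑C‑alkylation to fused cyclohexadienones, Ag/Cu‑promoted dearomatising cyclisation of phenol‑tethered ynones, and cinchona‑catalysed enantioselective conjugate addition of 1,3‑dicarbonyls and naphthols to alkynones.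

**Step 14**
Reactants: **16**
Product: **17** sodwanone B
Conditions: H2 (1 atm), RhCl(PPh3)3 10 mol%, benzene/EtOH, rt
Reagents that add atoms: none
Why: Wilkinson's catalyst reduces only the cis‑disubstituted ring‑A enone C=C (as in 1,4‑dien‑3‑one → 4‑en‑3‑one reductions) and leaves the two tetrasubstituted dienone alkenes and both ketones; the neutral conditions avoid base‑triggered retro‑Michael re‑aromatisation of the product.

---

**Compound list**

1 | 2,6‑dimethylphenol | Cc1cccc(C)c1O | starting material
2 | 2,6‑dimethyl‑1,4‑benzoquinone | CC1=CC(=O)C=C(C)C1=O | intermediate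
3 | 1‑methoxy‑2‑methyl‑1‑(trimethylsilyloxy)prop‑1‑ene | COC(O[Si](C)(C)C)=C(C)C | starting material
4 | 5‑hydroxy‑3,3,4,6‑tetramethyl‑1‑benzofuran‑2(3H)‑one | CC1(C)C(=O)Oc2cc(C)c(O)c(C)c12 | intermediate
5 | aryl triflate of 4 | CC1(C)C(=O)Oc2cc(C)c(OS(=O)(=O)C(F)(F)F)c(C)c12 | intermediate
6 | (2E,6E)‑farnesyl acetate | CC(=O)OC/C=C(\C)CC/C=C(\C)CCC=C(C)C | starting material
7 | (6S,7S,10S)‑6,7:10,11‑diepoxyfarnesyl acetate | CC(=O)OC/C=C(\C)CC[C@@H]1O[C@@]1(C)CC[C@@H]1OC1(C)C | intermediate
8 | (6S,7S,10S)‑6,7:10,11‑diepoxyfarnesol | OC/C=C(\C)CC[C@@H]1O[C@@]1(C)CC[C@@H]1OC1(C)C | intermediate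
9 | (6S,7S,10S)‑6,7:10,11‑diepoxyfarnesal | O=C/C=C(\C)CC[C@@H]1O[C@@]1(C)CC[C@@H]1OC1(C)C | intermediate
10 | (3E,7S,8S,11S)‑7,8:11,12‑diepoxy‑4,8,12‑trimethyltrideca‑1,3‑diene | C=C/C=C(\C)CC[C@@H]1O[C@@]1(C)CC[C@@H]1OC1(C)C | intermediate
11 | coupled diepoxy‑alkene aryl lactone | CC1(C)C(=O)Oc2cc(C)c(CC/C=C(\C)CC[C@@H]3O[C@@]3(C)CC[C@@H]3OC3(C)C)c(C)c12 | intermediate
12 | cascade product, exocyclic‑methylene isomer shown | CC1(C)C(=O)Oc2cc(C)c(CC[C@@H]3C(=C)CC[C@@H]4OC(C)(C)[C@@H](O)CC[C@]43C)c(C)c12 | intermediate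
13 | hydrogenated bicyclic alcohol aryl lactone | CC1(C)C(=O)Oc2cc(C)c(CC[C@@H]3[C@H](C)CC[C@@H]4OC(C)(C)[C@@H](O)CC[C@]43C)c(C)c12 | intermediate
14 | phenol ynone (open form) | C#CC(=O)C(C)(C)c1c(O)cc(C)c(CC[C@@H]2[C@H](C)CC[C@@H]3OC(C)(C)[C@@H](O)CC[C@]32C)c1C | intermediate
15 | catechol ynone ketone | C#CC(=O)C(C)(C)c1c(O)c(O)c(C)c(CC[C@@H]2[C@H](C)CC[C@@H]3OC(C)(C)C(=O)CC[C@]32C)c1C | intermediate
16 | dearomatised ring‑A enone (7,8‑didehydro‑sodwanone B) | CC1=C(CC[C@@H]2[C@H](C)CC[C@@H]3OC(C)(C)C(=O)CC[C@]32C)[C@@]2(C)C=CC(=O)C(C)(C)C2=C(O)C1=O | intermediate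
17 | sodwanone B | CC1=C(CC[C@@H]2[C@H](C)CC[C@@H]3OC(C)(C)C(=O)CC[C@]32C)[C@@]2(C)CCC(=O)C(C)(C)C2=C(O)C1=O | target

---

**Totals**
Total step count: 14.
Longest linear sequence: 11 steps (steps 4–14, from farnesyl acetate); the arene branch is steps 1–3.

**Three steps most likely to fail, with fallbacks**
- **Step 13 (asymmetric dearomative cyclisation).** The risks are O‑cyclisation of the neighbouring phenol and low enantioselectivity. Fallback: close ring A at the o‑quinone oxidation level. Convert lactone **13** to the cyclopropanol (Kulinkovich), oxidise to the o‑quinone, then open the cyclopropanol oxidatively (Mn(III) or photoredox) to a β‑keto radical that adds 6‑endo to the methyl‑bearing quinone carbon. This gives saturated ring A directly and cannot O‑cyclise, but the two angular‑methyl diastereomers must be separated.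
- **Step 9 (epoxide cascade with a plain alkene terminator).** The risks are modest yield and alkene mixtures. Fallback: redesign the terminator as an allylsilane (CH2SiMe3 in place of the vinylic methyl of **10**), so the cation is quenched by desilylation and only the exocyclic alkene forms.
- **Step 2 (quinone/ketene‑acetal annulation at a hindered position).** The risk is 1,2‑addition or low conversion. Fallback: use the quinone–enamine annulation with 4‑(2‑methylprop‑1‑enyl)morpholine to form the 2‑amino‑3,3‑dimethyl‑2,3‑dihydrobenzofuran‑5‑ol, carried as the lactol acetal. Late in the route, hydrolyse to the lactol, add ethynylmagnesium bromide, and let the IBX step also oxidise the propargylic alcohol to the ynone.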